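Ring A (C4a, C5, C6, C7, C8, C8a) is taken apart into three alkynes. The key step exploits two features. The two oxygens sit on adjacent C6 and C7, which maps onto a symmetric diborylethyne. The chain C4–C3–O2–C1 of ring B spans C4a and C8a like the tether of an oxa-1,7-diyne. One cobalt-catalysed [2+2+2] cocyclisation therefore forms C4a–C8a, C5–C6 and C7–C8 and closes rings A and B together, and no regioisomer can arise. The precursor is a racemic 2,4-dimethoxyphenyl ketone whose α-carbon (future C3) bears a propargyl and a propargyloxy group. Afterwards both C–B bonds become OMe and C3–C4 is dehydrogenated.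

Key step: step 4

Assumption: C3 is a stereocentre in 7 and in 9–13 but is sp2 in the target, so these compounds are carried as racemates (13 also as a mixture at selenium) and no stereocontrol is planned.

Step 1
Reactants: 1 propargyl alcohol; 2 2-chloro-N-methoxy-N-methylacetamide
Product: 3 N-methoxy-N-methyl-2-(prop-2-yn-1-yloxy)acetamide
Conditions: NaH (1.1 equiv), THF, 0 °C to rt
Reagents that add atoms: none
Why: Williamson ether synthesis, in which the alkoxide of 1 (the O–H is far more acidic than the alkynyl C–H) displaces the activated α-chloride of 2 by SN2, and this silver-free entry through an amide avoids both silver acetylide formation and the carbonyl attack that alkoxides show toward α-halo ketones.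

Step 2
Reactants: 3 N-methoxy-N-methyl-2-(prop-2-yn-1-yloxy)acetamide; 4 2,4-dimethoxyphenylmagnesium bromide (solution in THF)
Product: 5 1-(2,4-dimethoxyphenyl)-2-(prop-2-yn-1-yloxy)ethan-1-one
Conditions: 4 (2.2 equiv), THF, 0 °C; then 1 M HCl, 0 °C
Reagents that add atoms: none
Why: Weinreb ketone synthesis, in which the magnesium-chelated tetrahedral adduct should persist until the acidic quench so that only one aryl group is delivered, while the extra equivalent of 4 covers any deprotonation of the alkyne C–H, which work-up restores.

Step 3
Reactants: 5 1-(2,4-dimethoxyphenyl)-2-(prop-2-yn-1-yloxy)ethan-1-one; 6 propargyl bromide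
Product: 7 1-(2,4-dimethoxyphenyl)-2-(prop-2-yn-1-yloxy)pent-4-yn-1-one (racemic)
Conditions: LiN(SiMe3)2 (1.05 equiv), THF, −78 °C; DMPU, 6 (1.5 equiv), −78 to −30 °C
Reagents that add atoms: none
Why: Enolate alkylation (SN2) of an α-alkoxy aryl ketone that can enolise on one side only, where LiN(SiMe3)2 removes the α-proton but not the alkynyl proton, the cold DMPU-accelerated reaction with a reactive propargylic bromide should outrun both the [2,3]-Wittig shift of the propargyloxy enolate and a second alkylation, and the new centre (future C3) forms as a racemate that step 7 erases.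

Step 4
Reactants: 7 1-(2,4-dimethoxyphenyl)-2-(prop-2-yn-1-yloxy)pent-4-yn-1-one (racemic); 8 1,2-bis(4,4,5,5-tetramethyl-1,3,2-dioxaborolan-2-yl)ethyne
Product: 9 [6,7-bis(4,4,5,5-tetramethyl-1,3,2-dioxaborolan-2-yl)-3,4-dihydro-1H-isochromen-3-yl](2,4-dimethoxyphenyl)methanone (racemic)
Conditions: 8 (3 equiv), CpCo(CO)(dimethyl fumarate) (10 mol %), dry toluene, 110 °C, no light; 7 added by syringe pump over 8 h
Reagents that add atoms: none
Why: Thermal loss of CO and fumarate frees the CpCo fragment (monovalent cobalt), which binds both alkynes of 7 and couples them oxidatively at their inner carbons to a cobaltacyclopentadiene (trivalent cobalt) with the metal on C5 and C8, after which 8 coordinates and inserts and reductive elimination releases the arene and returns the catalyst. The closest known reaction type is the CpCo-catalysed [2+2+2] cocyclisation of α,ω-diynes with bulky bis(silyl) or boryl alkynes to fused benzenes, applied here to a new keto diyne. Ring B closes in the oxidative coupling, where the four-atom tether makes C4a–C8a formation an intramolecular six-membered closure, and ring A closes in the insertion and reductive elimination that form C5–C6 and C7–C8. No stereocentre is created, and the racemic C3 centre is a spectator. The step needs cross-selectivity between 7 and 8: 8 is too hindered to trimerise with itself at a useful rate and is present in excess, slow addition keeps 7 dilute so that the metallacycle meets 8 rather than a second diyne, and the symmetry of 8 together with the tether allows only one substitution pattern. A thermally activated precatalyst in the dark is chosen because an excited α-alkoxy aryl ketone would abstract hydrogen from its OCH2 group (Norrish–Yang chemistry), whereas ketone, ethers and pinacol boronates should be inert to low-valent cobalt.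

Step 5
Reactants: 9 [6,7-bis(4,4,5,5-tetramethyl-1,3,2-dioxaborolan-2-yl)-3,4-dihydro-1H-isochromen-3-yl](2,4-dimethoxyphenyl)methanone (racemic)
Product: 10 (6,7-dihydroxy-3,4-dihydro-1H-isochromen-3-yl)(2,4-dimethoxyphenyl)methanone (racemic)
Conditions: NaBO3·4H2O (6 equiv), THF/H2O 1:1, rt, N2; then aq. NH4Cl
Reagents that add atoms: sodium perborate tetrahydrate (NaBO3·4H2O), [Na+].[Na+].O[B-]1(O)OO[B-](O)(O)OO1
Why: Oxidation of aryl boronates (peroxide adds to boron, the aryl group shifts from boron to oxygen, and the borate is hydrolysed), run with mild perborate under nitrogen so that the ketone should see no Baeyer–Villiger reaction and the catechol is not carried on to the o-quinone.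

Step 6
Reactants: 10 (6,7-dihydroxy-3,4-dihydro-1H-isochromen-3-yl)(2,4-dimethoxyphenyl)methanone (racemic)
Product: 11 (6,7-dimethoxy-3,4-dihydro-1H-isochromen-3-yl)(2,4-dimethoxyphenyl)methanone (racemic)
Conditions: MeI (3 equiv), K2CO3 (4 equiv), acetone, 50 °C, N2
Reagents that add atoms: iodomethane, CI
Why: Williamson-type O-methylation of the two phenoxides, in which K2CO3 is basic enough for the phenols but not for C3–H, so C-methylation next to the ketone should not compete.

Step 7
Reactants: 11 (6,7-dimethoxy-3,4-dihydro-1H-isochromen-3-yl)(2,4-dimethoxyphenyl)methanone (racemic)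
Product: 14 (6,7-dimethoxy-1H-isochromen-3-yl)(2,4-dimethoxyphenyl)methanone, via C3 phenylselenide 12 (not isolated), via C3 selenoxide 13 (not isolated)
Conditions: LiN(iPr)2 (1.2 equiv), THF, −78 °C; PhSeCl (1.2 equiv), −78 °C; then AcOH, 30 % aq. H2O2 (3 equiv), 0 °C to rt, same flask
Reagents that add atoms: none
Why: α-Selenenylation of a ketone enolate followed by selenoxide syn-elimination, in which 11 has its only α-hydrogen at C3 and the selenoxide has β-hydrogens only at C4, so the C3=C4 bond is the sole possible outcome and the racemic centre disappears.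

Compound list
1 | propargyl alcohol | C#CCO | starting material
2 | 2-chloro-N-methoxy-N-methylacetamide | CON(C)C(=O)CCl | starting material
3 | N-methoxy-N-methyl-2-(prop-2-yn-1-yloxy)acetamide | CON(C)C(=O)COCC#C | intermediate
4 | 2,4-dimethoxyphenylmagnesium bromide | COc1ccc([Mg]Br)c(OC)c1 | starting material
5 | 1-(2,4-dimethoxyphenyl)-2-(prop-2-yn-1-yloxy)ethan-1-one | COc1ccc(C(=O)COCC#C)c(OC)c1 | intermediate
6 | propargyl bromide | C#CCBr | starting material
7 | 1-(2,4-dimethoxyphenyl)-2-(prop-2-yn-1-yloxy)pent-4-yn-1-one, racemic | COc1ccc(C(=O)C(CC#C)OCC#C)c(OC)c1 | intermediate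
8 | 1,2-bis(4,4,5,5-tetramethyl-1,3,2-dioxaborolan-2-yl)ethyne | CC1(C)OB(C#CB2OC(C)(C)C(C)(C)O2)OC1(C)C | starting material
9 | [6,7-bis(4,4,5,5-tetramethyl-1,3,2-dioxaborolan-2-yl)-3,4-dihydro-1H-isochromen-3-yl](2,4-dimethoxyphenyl)methanone, racemic | COc1ccc(C(=O)C2Cc3cc(B4OC(C)(C)C(C)(C)O4)c(B5OC(C)(C)C(C)(C)O5)cc3CO2)c(OC)c1 | intermediate
10 | (6,7-dihydroxy-3,4-dihydro-1H-isochromen-3-yl)(2,4-dimethoxyphenyl)methanone, racemic | COc1ccc(C(=O)C2Cc3cc(O)c(O)cc3CO2)c(OC)c1 | intermediate
11 | (6,7-dimethoxy-3,4-dihydro-1H-isochromen-3-yl)(2,4-dimethoxyphenyl)methanone, racemic | COc1ccc(C(=O)C2Cc3cc(OC)c(OC)cc3CO2)c(OC)c1 | intermediate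
12 | [6,7-dimethoxy-3-(phenylselanyl)-3,4-dihydro-1H-isochromen-3-yl](2,4-dimethoxyphenyl)methanone, racemic | COc1ccc(C(=O)C2(Cc3cc(OC)c(OC)cc3CO2)[Se]c4ccccc4)c(OC)c1 | intermediate
13 | [6,7-dimethoxy-3-(phenylseleninyl)-3,4-dihydro-1H-isochromen-3-yl](2,4-dimethoxyphenyl)methanone, racemic, mixture at selenium | COc1ccc(C(=O)C2(Cc3cc(OC)c(OC)cc3CO2)[Se](=O)c4ccccc4)c(OC)c1 | intermediate
14 | (6,7-dimethoxy-1H-isochromen-3-yl)(2,4-dimethoxyphenyl)methanone | COc1ccc(C(=O)C2=Cc3cc(OC)c(OC)cc3CO2)c(OC)c1 | target

Total step count: 7. Longest linear sequence: 7 (steps 1 to 7).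

Steps most likely to fail

Step 4. The hindered alkyne 8 may enter the cobaltacyclopentadiene too slowly. A second molecule of 7 would then be taken up instead (oligomerisation), or the metal would be trapped as an inert cyclobutadiene complex. The fallback gives up the de novo arene and builds ring B onto a bought dimethoxybenzene. It sets out from Grignard reagent 4 and comes back to the route at 11.
- CuI-catalysed opening of purchased methyl oxirane-2-carboxylate at its CH2 terminus by purchased 3,4-dimethoxyphenylmagnesium bromide should give methyl 3-(3,4-dimethoxyphenyl)-2-hydroxypropanoate F1.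
- An oxa-Pictet–Spengler reaction with paraformaldehyde in CF3CO2H should close ring B para to the ring methoxy group meta to the side chain and give methyl 6,7-dimethoxy-3,4-dihydro-1H-isochromene-3-carboxylate F2.
- Aminolysis with MeNHOMe·HCl and AlMe3 should give N,6,7-trimethoxy-N-methyl-3,4-dihydro-1H-isochromene-3-carboxamide F3.
- Addition of 4 under the conditions of step 2 should give 11, from which step 7 follows unchanged.

Step 3. The propargyloxy enolate may undergo a [2,3]-sigmatropic shift to an allenyl carbinol. Proton exchange between enolate and product may also lead to double alkylation. The fallback forms the C–O bond at an alkoxide, not the C–C bond at an enolate that carries the propargyl ether. It sets out from propargyl bromide 6 and comes back at 7.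
- Zn-mediated Barbier addition of 6 to purchased ethyl glyoxylate should give ethyl 2-hydroxypent-4-ynoate F4.
- O-alkylation with NaH (1.0 equiv) and a second portion of 6 should give ethyl 2-(prop-2-yn-1-yloxy)pent-4-ynoate F5.
- AlMe3-mediated aminolysis with MeNHOMe·HCl should give N-methoxy-N-methyl-2-(prop-2-yn-1-yloxy)pent-4-ynamide F6.
- An excess of 4, which also covers both alkyne protons, should then give 7.

Step 7. Enolisation of the hindered tertiary C3–H may be incomplete. The electron-rich C3=C4 bond may also be over-oxidised by the peroxyseleninic acid that forms from excess peroxide. The fallback replaces selenium and peroxide by palladium. It sets out from 11 and comes back at 14.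
- Me3SiOTf and Et3N in CH2Cl2 should convert 11 into [(6,7-dimethoxy-1,4-dihydro-3H-isochromen-3-ylidene)(2,4-dimethoxyphenyl)methoxy]trimethylsilane F7, as an E/Z mixture.
- A Saegusa–Ito oxidation with Pd(OAc)2 in MeCN should give 14 by β-hydride elimination from C4 of the palladium enolate.

Further compounds
F1 | step 4 | methyl 3-(3,4-dimethoxyphenyl)-2-hydroxypropanoate, racemic | COC(=O)C(O)Cc1ccc(OC)c(OC)c1
F2 | step 4 | methyl 6,7-dimethoxy-3,4-dihydro-1H-isochromene-3-carboxylate, racemic | COC(=O)C1Cc2cc(OC)c(OC)cc2CO1
F3 | step 4 | N,6,7-trimethoxy-N-methyl-3,4-dihydro-1H-isochromene-3-carboxamide, racemic | CON(C)C(=O)C1Cc2cc(OC)c(OC)cc2CO1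
F4 | step 3 | ethyl 2-hydroxypent-4-ynoate, racemic | CCOC(=O)C(O)CC#C
F5 | step 3 | ethyl 2-(prop-2-yn-1-yloxy)pent-4-ynoate, racemic | CCOC(=O)C(CC#C)OCC#C
F6 | step 3 | N-methoxy-N-methyl-2-(prop-2-yn-1-yloxy)pent-4-ynamide, racemic | CON(C)C(=O)C(CC#C)OCC#C
F7 | step 7 | [(6,7-dimethoxy-1,4-dihydro-3H-isochromen-3-ylidene)(2,4-dimethoxyphenyl)methoxy]trimethylsilane, E/Z mixture | COc1ccc(C(O[Si](C)(C)C)=C2Cc3cc(OC)c(OC)cc3CO2)c(OC)c1
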